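**Retrosynthetic overview**

1. Feature: in the hydroazulene (five-membered ring C1–C2–C3–C4–C5, seven-membered ring C1–C5–C6–C7–C8–C9–C10) the oxygen-bearing C10 lies between the quaternary C1 and C9, and the oxygen-bearing C6 between C5 and C7. C1–C10–C9 is therefore read as an oxyallyl cation, C5=C6(O)–C7=C8(Me) as a 2-oxygenated diene, and C2–C3–C4 as their tether.
2. Target 29 ⇐ (desilylation, angelate, Luche reduction, Saegusa oxidation, aroate, directed reduction) 4β-hydroxydaucane-6,10-dione 16 ⇐ cycloadduct 15.
3. 15 ⇐ intramolecular (4+3) cycloaddition forming C1–C5 and C8–C9 from bis(silyl enol ether) 13. The chloro ketone enters as its enol silyl ether, because any enolisation that makes the C5=C6 dienol ether also enolises C10 toward C9.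
4. 13 ⇐ chloro enone 12 ⇐ keto aldehyde 3 (aldehyde + (E)-propenyl; methyl ketone + 1,1-dichloroethyllithium, which brings C10, C9 and the C1 chloride) ⇐ ozonolysis of (S)-terpinen-4-ol, which supplies C1–C6, both branches and the C4 stereocentre.
5. Ring order: no ring before step 8, where both rings form together; C4 controls C1 and C5, and C6 and C10 are set afterwards by reductions.

Key step: step 8

Assumption: (S)-terpinen-4-ol of high enantiomeric purity is taken as the commercial starting material; daucane locants (five-membered ring C1–C5, seven-membered ring C1, C5–C10) are used for all intermediates, and β is the face of the C1 methyl.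

**Route**

Step 1
Reactants: 1 (S)-terpinen-4-ol
Product: 2 (S)-terpinen-4-ol triethylsilyl ether
Conditions: TESOTf, 2,6-lutidine, CH2Cl2, 0 °C
Reagents that add atoms: triethylsilyl trifluoromethanesulfonate, CC[Si](CC)(CC)OS(=O)(=O)C(F)(F)F
Why: Silyl triflate silylation protects the hindered tertiary alcohol without touching the ring alkene or the C4 stereocentre.

Step 2
Reactants: 2 (S)-terpinen-4-ol triethylsilyl ether
Product: 3 (S)-6-oxo-3-(propan-2-yl)-3-(triethylsilyloxy)heptanal
Conditions: O3, CH2Cl2, −78 °C; PPh3, −78 → 23 °C; used directly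
Reagents that add atoms: ozone, [O-][O+]=O
Why: Ozonolysis with reductive work-up cleaves the trisubstituted ring alkene into the methyl ketone (carbon C1 with its methyl) and the aldehyde (C6), and the silyl ether is inert to ozone.

Step 3
Reactants: 3 (S)-6-oxo-3-(propan-2-yl)-3-(triethylsilyloxy)heptanal; 4 (E)-1-bromoprop-1-ene
Product: 5 (5S,8E)-7-hydroxy-5-(propan-2-yl)-5-(triethylsilyloxy)dec-8-en-2-one
Conditions: CrCl2 (4 equiv.), NiCl2 (2 mol%), DMF, 23 °C
Reagents that add atoms: none
Why: In this Nozaki–Hiyama–Kishi coupling the alkenylchromium species forms with retention of the E geometry and adds to the aldehyde only, leaving the methyl ketone; the new carbinol centre forms as a mixture that is erased by the oxidation of step 6.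

Step 4
Reactants: 5 (5S,8E)-7-hydroxy-5-(propan-2-yl)-5-(triethylsilyloxy)dec-8-en-2-one
Product: 6 (5S,8E)-5-(propan-2-yl)-5-(triethylsilyloxy)-7-(trimethylsilyloxy)dec-8-en-2-one
Conditions: TMSCl, imidazole, CH2Cl2, 0 °C; used crude
Reagents that add atoms: chlorotrimethylsilane, C[Si](C)(C)Cl
Why: Silylation of the secondary allylic alcohol ensures that the basic carbenoid of step 5 meets only the ketone.

Step 5
Reactants: 6 (5S,8E)-5-(propan-2-yl)-5-(triethylsilyloxy)-7-(trimethylsilyloxy)dec-8-en-2-one; 7 1,1-dichloroethane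
Product: 11 (6S,9E)-3-chloro-8-hydroxy-3-methyl-6-(propan-2-yl)-6-(triethylsilyloxy)undec-9-en-2-one, via lithium dichloroalkoxide 8 (not isolated), via 2-chlorooxirane 9 (not isolated), via silylated chloro ketone 10 (not isolated)
Conditions: 7, n-BuLi, THF/Et2O/pentane, −105 °C; add 6, −105 → 23 °C, then 45 °C; citric acid, MeOH, 0 °C
Reagents that add atoms: none
Why: This is the carbenoid route from ketones to α-chloro ketones: 1,1-dichloroethyllithium adds to the methyl ketone, the alkoxide closes to the 2-chlorooxirane on warming, and this rearranges with chlorine migration to the tertiary α-chloro methyl ketone; the mild acid removes only the trimethylsilyl ether, and C1 forms as both epimers, which converge in step 8.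

Step 6
Reactants: 11 (6S,9E)-3-chloro-8-hydroxy-3-methyl-6-(propan-2-yl)-6-(triethylsilyloxy)undec-9-en-2-one
Product: 12 (6S,9E)-3-chloro-3-methyl-6-(propan-2-yl)-6-(triethylsilyloxy)undec-9-ene-2,8-dione
Conditions: Dess–Martin periodinane, NaHCO3, CH2Cl2, 0 → 23 °C
Reagents that add atoms: none
Why: Dess–Martin oxidation converts the allylic alcohol into the (E)-enone under buffered, non-basic conditions that leave the α-chloro ketone, the silyl ether and the alkene geometry unchanged.

Step 7
Reactants: 12 (6S,9E)-3-chloro-3-methyl-6-(propan-2-yl)-6-(triethylsilyloxy)undec-9-ene-2,8-dione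
Product: 13 (7Z,9E)-3-chloro-3-methyl-6-(propan-2-yl)-6-(triethylsilyloxy)-2,8-bis(triisopropylsilyloxy)undeca-1,7,9-triene
Conditions: TIPSOTf (3 equiv.), Et3N, CH2Cl2, −20 → 23 °C; filtration through Et3N-deactivated silica
Reagents that add atoms: triisopropylsilyl trifluoromethanesulfonate, CC(C)[Si](OS(=O)(=O)C(F)(F)F)(C(C)C)C(C)C
Why: Soft enolisation (silyl triflate and amine) silylates both ketones: the enone reacts at its α' carbon C5 to give the cross-conjugated 2-silyloxydiene as the (Z)-enol ether (C4 trans to C7), and the chloro ketone, which can enolise only toward C9, gives the 2-silyloxyallyl chloride that serves as the cation precursor.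

Step 8
Reactants: 13 (7Z,9E)-3-chloro-3-methyl-6-(propan-2-yl)-6-(triethylsilyloxy)-2,8-bis(triisopropylsilyloxy)undeca-1,7,9-triene
Product: 15 4β-(triethylsilyloxy)-6-(triisopropylsilyloxy)dauc-6-en-10-one, via 2-silyloxyallyl cation perchlorate 14 (not isolated)
Conditions: AgClO4 (1.2 equiv.), 2,6-di-tert-butyl-4-methylpyridine, CH3NO2/CH2Cl2, −25 → 0 °C, 0.005 M; aq. NaHCO3
Reagents that add atoms: none
Why: AgClO4 takes the tertiary allylic chloride from 13 (both C1 epimers give the same ion) to form the 2-silyloxyallyl cation 14 over C1–C10–C9, whose tertiary terminus C1 bonds to the enol ether carbon C5 of the tethered 2-silyloxydiene while C9 bonds to C8, either in one extended (chair-like) transition state or stepwise through the O-silylated enone cation followed by Mukaiyama–Michael closure, after which the C10 silyl group is lost to perchlorate and the bicarbonate quench leaves the C10 ketone beside the C6=C7 enol ether. The closest known reactions are the silver-mediated (4+3) cycloaddition of 2-silyloxyallyl cations, generated from enol silyl ethers of tertiary α-chloro ketones, with 1,3-dienes, and the intramolecular oxyallyl cation (4+3) cycloaddition with a diene on a three-atom tether to bicyclo[5.3.0]decenones. The five-membered ring C1–C2–C3–C4–C5 closes by 5-exo attack of C5 on the cation terminus C1 across the C2–C4 tether, and the seven-membered ring C1–C5–C6–C7–C8–C9–C10 closes by the (4+3) union of the allyl termini C1 and C9 with the diene termini C5 and C8 (in the stepwise limit a 7-endo addition of C9 to C8). At C5, allylic 1,3-strain in the (Z)-enol ether keeps the C4 oxygen, the smaller C4 substituent, in the plane beside the C6 silyloxy group and turns the isopropyl group away, so that C1 arrives on the diene face that leaves C6 cis to the C4 oxygen; at C1, the two bulky silyloxy groups on C10 and C6 disfavour the compact array, and the extended array places the C1 methyl over the diene, which gives the trans ring fusion with the methyl cis to the C4 oxygen and trans to H5; at C8, the (E)-propenyl terminus puts the methyl cis to C4 on the seven-membered ring, a centre that is removed in step 14. The step needs (4+3) periselectivity over (3+2) closure and proton loss, and the correct C1/C4 relationship, which cannot be repaired later: the trans disposition of the two arms on the new cyclopentane rules out a five-membered (3+2) closure, and only a wrong C5 configuration with correct C1 would remain repairable, by enolisation through the C6 ketone after step 9.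

Step 9
Reactants: 15 4β-(triethylsilyloxy)-6-(triisopropylsilyloxy)dauc-6-en-10-one
Product: 16 4β-hydroxydaucane-6,10-dione
Conditions: aq. HF, MeCN, 0 → 23 °C
Reagents that add atoms: none
Why: Acidic fluoride desilylation protonates the enol ether at C7 to release the C6 ketone and cleaves the triethylsilyl ether, giving the β-hydroxy diketone under conditions too mild for retro-aldol cleavage or dehydration; C5 becomes epimerisable here.

Step 10
Reactants: 16 4β-hydroxydaucane-6,10-dione
Product: 17 4β,6α-dihydroxydaucan-10-one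
Conditions: Me4NBH(OAc)3, MeCN/AcOH (1:1), −30 → 0 °C
Reagents that add atoms: none
Why: In this Evans–Saksena hydroxyl-directed reduction the C4 hydroxyl binds the triacetoxyborohydride and delivers hydride to the β face of the neighbouring C6 carbonyl, giving the 6α (anti) alcohol, while the C10 ketone lies on the other face of the cyclopentane, has no β-hydroxyl and is not reduced by this mild reagent.

Step 11
Reactants: 18 4-hydroxybenzoic acid
Product: 20 4-(triisopropylsilyloxy)benzoic acid, via bis-silylated benzoate 19 (not isolated)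
Conditions: TIPSCl (2.2 equiv.), imidazole, DMF, 23 °C; AcOH/THF/H2O, 23 °C
Reagents that add atoms: chlorotriisopropylsilane, CC(C)[Si](Cl)(C(C)C)C(C)C
Why: Exhaustive silylation followed by selective hydrolysis of the labile silyl ester leaves the phenol protected as its robust silyl ether.

Step 12
Reactants: 17 4β,6α-dihydroxydaucan-10-one; 20 4-(triisopropylsilyloxy)benzoic acid
Product: 21 4β-hydroxy-10-oxodaucan-6α-yl 4-(triisopropylsilyloxy)benzoate
Conditions: EDC·HCl, DMAP, CH2Cl2, 23 °C
Reagents that add atoms: none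
Why: Steglich esterification acylates the secondary C6 hydroxyl with retention, and the tertiary C4 hydroxyl does not react.

Step 13
Reactants: 21 4β-hydroxy-10-oxodaucan-6α-yl 4-(triisopropylsilyloxy)benzoate
Product: 22 4β,10-bis(trimethylsilyloxy)dauc-9-en-6α-yl 4-(triisopropylsilyloxy)benzoate
Conditions: TMSOTf (3 equiv.), Et3N, CH2Cl2, 0 °C; used crude
Reagents that add atoms: trimethylsilyl trifluoromethanesulfonate, C[Si](C)(C)OS(=O)(=O)C(F)(F)F
Why: Silyl triflate and amine enolise C10 toward C9, the only possible direction because C1 is quaternary, and silylate the C4 hydroxyl at the same time.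

Step 14
Reactants: 22 4β,10-bis(trimethylsilyloxy)dauc-9-en-6α-yl 4-(triisopropylsilyloxy)benzoate
Product: 24 4β-hydroxy-10-oxodauc-8-en-6α-yl 4-(triisopropylsilyloxy)benzoate, via silylated enone 23 (not isolated)
Conditions: Pd(OAc)2 (1.1 equiv.), MeCN, 23 °C; 1 M HCl, THF, 0 °C
Reagents that add atoms: none
Why: In this Saegusa–Ito oxidation the palladium enolate bound at C9 loses H8 by β-hydride elimination to give the C8=C9 enone, and the brief acid wash frees the C4 hydroxyl without touching the aryl silyl ether.

Step 15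
Reactants: 24 4β-hydroxy-10-oxodauc-8-en-6α-yl 4-(triisopropylsilyloxy)benzoate
Product: 25 4β,10β-dihydroxydauc-8-en-6α-yl 4-(triisopropylsilyloxy)benzoate
Conditions: NaBH4, CeCl3·7H2O, MeOH, −78 °C
Reagents that add atoms: none
Why: Luche reduction gives clean 1,2-reduction of the enone, and hydride adds to C10 from the α face, opposite the adjacent angular C1 methyl, to give the 10β alcohol cis to that methyl.

Step 16
Reactants: 25 4β,10β-dihydroxydauc-8-en-6α-yl 4-(triisopropylsilyloxy)benzoate; 26 angelic acid
Product: 28 10β-angeloyloxy-4β-hydroxydauc-8-en-6α-yl 4-(triisopropylsilyloxy)benzoate, via mixed anhydride 27 (not isolated)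
Conditions: 26, 2,4,6-trichlorobenzoyl chloride, Et3N, toluene, 23 °C; then 25, toluene, 80 °C
Reagents that add atoms: none
Why: Yamaguchi-type esterification through the mixed anhydride, run without DMAP, acylates the hindered allylic C10 hydroxyl at the less hindered angeloyl carbonyl and keeps the (Z) geometry of the angelate, while the tertiary C4 hydroxyl is inert.

Step 17
Reactants: 28 10β-angeloyloxy-4β-hydroxydauc-8-en-6α-yl 4-(triisopropylsilyloxy)benzoate
Product: 29 10β-angeloyloxy-4β-hydroxydauc-8-en-6α-yl 4-hydroxybenzoate (CNP0273650.10)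
Conditions: Bu4NF, AcOH (1:1), THF, 0 °C
Reagents that add atoms: none
Why: Buffered fluoride desilylation cleaves the aryl silyl ether quickly, since phenoxide leaves silicon readily, and the buffer protects the two esters, the allylic angelate and its (Z) geometry.

**Compound list**

1 | (S)-terpinen-4-ol, (S)-4-methyl-1-(propan-2-yl)cyclohex-3-en-1-ol | CC1=CC[C@](O)(C(C)C)CC1 | starting material
2 | (S)-terpinen-4-ol triethylsilyl ether | CC1=CC[C@](O[Si](CC)(CC)CC)(C(C)C)CC1 | intermediate
3 | (S)-6-oxo-3-(propan-2-yl)-3-(triethylsilyloxy)heptanal | CC(=O)CC[C@@](O[Si](CC)(CC)CC)(C(C)C)CC=O | intermediate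
4 | (E)-1-bromoprop-1-ene | C/C=C/Br | starting material
5 | (5S,8E)-7-hydroxy-5-(propan-2-yl)-5-(triethylsilyloxy)dec-8-en-2-one, both C7 epimers | CC(=O)CC[C@@](O[Si](CC)(CC)CC)(C(C)C)CC(O)/C=C/C | intermediate
6 | (5S,8E)-5-(propan-2-yl)-5-(triethylsilyloxy)-7-(trimethylsilyloxy)dec-8-en-2-one, both C7 epimers | CC(=O)CC[C@@](O[Si](CC)(CC)CC)(C(C)C)CC(O[Si](C)(C)C)/C=C/C | intermediate
7 | 1,1-dichloroethane | CC(Cl)Cl | starting material
8 | lithium dichloroalkoxide, adduct of 1,1-dichloroethyllithium to the ketone of 6 (not isolated) | CC(Cl)(Cl)C(C)([O-])CC[C@@](O[Si](CC)(CC)CC)(C(C)C)CC(O[Si](C)(C)C)/C=C/C.[Li+] | intermediate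
9 | 2-chlorooxirane, 2-chloro-2,3-dimethyl-3-[(3S,6E)-3-(propan-2-yl)-3-(triethylsilyloxy)-5-(trimethylsilyloxy)oct-6-en-1-yl]oxirane (not isolated) | CC1(Cl)OC1(C)CC[C@@](O[Si](CC)(CC)CC)(C(C)C)CC(O[Si](C)(C)C)/C=C/C | intermediate
10 | silylated chloro ketone, (6S,9E)-3-chloro-3-methyl-6-(propan-2-yl)-6-(triethylsilyloxy)-8-(trimethylsilyloxy)undec-9-en-2-one (not isolated) | CC(=O)C(C)(Cl)CC[C@@](O[Si](CC)(CC)CC)(C(C)C)CC(O[Si](C)(C)C)/C=C/C | intermediate
11 | (6S,9E)-3-chloro-8-hydroxy-3-methyl-6-(propan-2-yl)-6-(triethylsilyloxy)undec-9-en-2-one, epimers at C3 and C8 | CC(=O)C(C)(Cl)CC[C@@](O[Si](CC)(CC)CC)(C(C)C)CC(O)/C=C/C | intermediate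
12 | (6S,9E)-3-chloro-3-methyl-6-(propan-2-yl)-6-(triethylsilyloxy)undec-9-ene-2,8-dione, both C3 epimers | CC(=O)C(C)(Cl)CC[C@@](O[Si](CC)(CC)CC)(C(C)C)CC(=O)/C=C/C | intermediate
13 | (7Z,9E)-3-chloro-3-methyl-6-(propan-2-yl)-6-(triethylsilyloxy)-2,8-bis(triisopropylsilyloxy)undeca-1,7,9-triene, configuration at the triethylsilyloxy carbon as in 1, both C3 epimers | C=C(O[Si](C(C)C)(C(C)C)C(C)C)C(C)(Cl)CC[C@@](O[Si](CC)(CC)CC)(C(C)C)/C=C(O[Si](C(C)C)(C(C)C)C(C)C)/C=C/C | intermediate
14 | 2-silyloxyallyl cation perchlorate from 13, cation over C1–C10–C9 (not isolated) | C=C(O[Si](C(C)C)(C(C)C)C(C)C)[C+](C)CC[C@@](O[Si](CC)(CC)CC)(C(C)C)/C=C(O[Si](C(C)C)(C(C)C)C(C)C)/C=C/C.[O-]Cl(=O)(=O)=O | intermediate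
15 | 4β-(triethylsilyloxy)-6-(triisopropylsilyloxy)dauc-6-en-10-one, trans-fused, C1 methyl β, H5 α, C8 methyl β | O=C1C[C@@H](C)C=C(O[Si](C(C)C)(C(C)C)C(C)C)[C@@H]2[C@]1(C)CC[C@@]2(O[Si](CC)(CC)CC)C(C)C | intermediate
16 | 4β-hydroxydaucane-6,10-dione, trans-fused | O=C1C[C@@H](C)CC(=O)[C@@H]2[C@]1(C)CC[C@@]2(O)C(C)C | intermediate
17 | 4β,6α-dihydroxydaucan-10-one | O=C1C[C@@H](C)C[C@H](O)[C@@H]2[C@]1(C)CC[C@@]2(O)C(C)C | intermediate
18 | 4-hydroxybenzoic acid | OC(=O)c1ccc(O)cc1 | starting material
19 | bis-silylated benzoate, triisopropylsilyl 4-(triisopropylsilyloxy)benzoate (not isolated) | CC(C)[Si](OC(=O)c1ccc(O[Si](C(C)C)(C(C)C)C(C)C)cc1)(C(C)C)C(C)C | intermediate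
20 | 4-(triisopropylsilyloxy)benzoic acid | OC(=O)c1ccc(O[Si](C(C)C)(C(C)C)C(C)C)cc1 | intermediate
21 | 4β-hydroxy-10-oxodaucan-6α-yl 4-(triisopropylsilyloxy)benzoate | O=C1C[C@@H](C)C[C@H](OC(=O)c3ccc(O[Si](C(C)C)(C(C)C)C(C)C)cc3)[C@@H]2[C@]1(C)CC[C@@]2(O)C(C)C | intermediate
22 | 4β,10-bis(trimethylsilyloxy)dauc-9-en-6α-yl 4-(triisopropylsilyloxy)benzoate | C[Si](C)(C)OC1=C[C@@H](C)C[C@H](OC(=O)c3ccc(O[Si](C(C)C)(C(C)C)C(C)C)cc3)[C@@H]2[C@]1(C)CC[C@@]2(O[Si](C)(C)C)C(C)C | intermediate
23 | silylated enone, 10-oxo-4β-(trimethylsilyloxy)dauc-8-en-6α-yl 4-(triisopropylsilyloxy)benzoate (not isolated) | O=C1C=C(C)C[C@H](OC(=O)c3ccc(O[Si](C(C)C)(C(C)C)C(C)C)cc3)[C@@H]2[C@]1(C)CC[C@@]2(O[Si](C)(C)C)C(C)C | intermediate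
24 | 4β-hydroxy-10-oxodauc-8-en-6α-yl 4-(triisopropylsilyloxy)benzoate | O=C1C=C(C)C[C@H](OC(=O)c3ccc(O[Si](C(C)C)(C(C)C)C(C)C)cc3)[C@@H]2[C@]1(C)CC[C@@]2(O)C(C)C | intermediate
25 | 4β,10β-dihydroxydauc-8-en-6α-yl 4-(triisopropylsilyloxy)benzoate | O[C@H]1C=C(C)C[C@H](OC(=O)c3ccc(O[Si](C(C)C)(C(C)C)C(C)C)cc3)[C@@H]2[C@]1(C)CC[C@@]2(O)C(C)C | intermediate
26 | angelic acid, (Z)-2-methylbut-2-enoic acid | C/C=C(/C)C(=O)O | starting material
27 | mixed anhydride of angelic acid and 2,4,6-trichlorobenzoic acid (not isolated) | C/C=C(/C)C(=O)OC(=O)c1c(Cl)cc(Cl)cc1Cl | intermediate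
28 | 10β-angeloyloxy-4β-hydroxydauc-8-en-6α-yl 4-(triisopropylsilyloxy)benzoate | C/C=C(/C)C(=O)O[C@H]1C=C(C)C[C@H](OC(=O)c2ccc(O[Si](C(C)C)(C(C)C)C(C)C)cc2)[C@@H]2[C@]1(C)CC[C@@]2(O)C(C)C | intermediate
29 | CNP0273650.10, 10β-angeloyloxy-4β-hydroxydauc-8-en-6α-yl 4-hydroxybenzoate | C/C=C(/C)C(=O)O[C@H]1C=C(C)C[C@H](OC(=O)c2ccc(O)cc2)[C@@H]2[C@]1(C)CC[C@@]2(O)C(C)C | target

**Step count and risks**

Total step count: 17. Longest linear sequence: 16 (steps 1–10 and 12–17 from 1; step 11 is a one-step side branch). The cation precursor 13 is reached in 7 steps.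

Steps most likely to fail, in order of risk:

1. Step 8. What may go wrong: the first-formed silyloxyallyl cation loses its silyl group before C9 reaches C8 (interrupted annulation); the tertiary cation loses a proton to give dienes; the C4 silyloxy oxygen captures the cation; or C1 bonds from the diene face that puts C10 cis to the C4 oxygen. Fallback, setting out from 13 and separating the two bond formations: ZnCl2 (1 equiv.) in CH2Cl2/Et2O at −40 °C carries out only the alkylation of the enol ether carbon C5 by the 2-silyloxyallyl chloride, a known route from silyl enol ethers to 1,4-dicarbonyl compounds. With the two arms trans this should give the cyclopentane enone silyl enol ether F1. A separate intramolecular Mukaiyama–Michael addition of C9 to C8 (TMSOTf, CH2Cl2, −78 °C; aqueous work-up) then closes the seven-membered ring to 4β-(triethylsilyloxy)daucane-6,10-dione F2 (C8 epimers, of no consequence because C8 becomes sp2 in step 14). F2 under the conditions of step 9 gives 16, where the route is rejoined.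

2. Step 5. What may go wrong: the carbenoid enolises the methyl ketone instead of adding to it, or the chlorooxirane rearranges by methyl shift or proton loss instead of chlorine migration. Fallback, setting out from 6 and replacing the carbenoid by olefination and electrophilic chlorination: lithiated (1-methoxyethyl)diphenylphosphine oxide (LiN(iPr)2, THF, −78 °C) adds to the ketone to give the β-hydroxy phosphine oxide F3 (Horner–Wittig addition). NaH in DMF at 50 °C eliminates diphenylphosphinate to give the methyl enol ether F4 (either alkene isomer serves). N-chlorosuccinimide in wet THF with NaHCO3 at 0 °C chlorinates the enol ether at C1 and hydrolyses the oxocarbenium ion to the silylated chloro ketone 10, and the citric acid treatment of step 5 then gives 11, where the route is rejoined.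

3. Step 10. What may go wrong: ligand exchange at the hindered tertiary hydroxyl is slow, or hydride reaches C6 from the α face, so that the 6β alcohol accumulates. Fallback, setting out from 16 and replacing retentive acylation by inversion: chelation-controlled reduction with external hydride (Et2BOMe, NaBH4, THF/MeOH, −78 °C; Narasaka–Prasad reduction), which activates only the β-hydroxy ketone and takes hydride from the face opposite the chelate, is used to prepare the 6β-alcohol F5 deliberately. Mitsunobu esterification of F5 with acid 20 (PPh3, diisopropyl azodicarboxylate, toluene, 0 → 23 °C) then installs the aroate with inversion at C6 and rejoins the route at 21.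

Further compounds
F1 | step 8 | cyclopentane enone silyl enol ether, (E)-1-[2-methyl-5-(propan-2-yl)-5-(triethylsilyloxy)-2-(1-triisopropylsilyloxyvinyl)cyclopentyl]but-2-en-1-one with C1–C5 formed and C8–C9 open, both arms trans, crotonoyl cis to the C4 silyloxy group | C=C(O[Si](C(C)C)(C(C)C)C(C)C)[C@@]1(C)CC[C@@](O[Si](CC)(CC)CC)(C(C)C)[C@@H]1C(=O)/C=C/C
F2 | step 8 | 4β-(triethylsilyloxy)daucane-6,10-dione, C8 epimers | O=C1CC(C)CC(=O)[C@@H]2[C@]1(C)CC[C@@]2(O[Si](CC)(CC)CC)C(C)C
F3 | step 5 | β-hydroxy phosphine oxide, adduct of lithiated (1-methoxyethyl)diphenylphosphine oxide to the ketone of 6 | COC(C)(C(C)(O)CC[C@@](O[Si](CC)(CC)CC)(C(C)C)CC(O[Si](C)(C)C)/C=C/C)P(=O)(c1ccccc1)c1ccccc1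
F4 | step 5 | methyl enol ether, (6S,9E)-2-methoxy-3-methyl-6-(propan-2-yl)-6-(triethylsilyloxy)-8-(trimethylsilyloxy)undeca-2,9-diene, both enol ether isomers | COC(C)=C(C)CC[C@@](O[Si](CC)(CC)CC)(C(C)C)CC(O[Si](C)(C)C)/C=C/C
F5 | step 10 | 6β-alcohol, 4β,6β-dihydroxydaucan-10-one | O=C1C[C@@H](C)C[C@@H](O)[C@@H]2[C@]1(C)CC[C@@]2(O)C(C)C
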